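**Retrosynthetic overview**
1. The target is (2S)-luteoliflavan-(4β→8)-(−)-epigallocatechin 3-O-gallate; the last disconnection is the hydrogenolysis of twelve O-benzyl groups.
2. The interflavan bond C4(upper C-ring)–C8(lower A-ring) is made from two C–H bonds by an oxidative cross-dehydrogenative coupling of tetra-O-benzyl-(2S)-flavan 4 with octa-O-benzyl-EGCG 8; this step also sets C4.
3. Enabling feature: the C4H2 of the upper pyran ring sits on an A-ring oxygenated at C5, C7 and C8a (ortho, para, ortho to C4a) and has no oxygen at C3, so it is a good hydride donor. C8–H of the lower A-ring, between O7 and the ring oxygen O1, is the most nucleophilic aromatic CH.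
4. Flavan 4 comes from (+)-catechin by benzylation and radical removal of the 3-OH (C2 from the chiral pool); 8 comes from (−)-epigallocatechin by benzylation of its five phenols and esterification of the 3-OH with tri-O-benzylgallic acid 7.
5. No ring is formed in the route: both chroman units are taken ring-complete from the chiral pool.

Key step: step 6

Remark: the upper unit is read as a (2S,4R)-flavan with the 2-aryl and 4-aryl groups trans, the lower unit as (2R,3R)-EGCG. In step 6 compound 8 is used in threefold excess and the surplus is to be recovered.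

**Step 1**
Reactants: 1 (+)-catechin
Product: 2 5,7,3',4'-tetra-O-benzyl-(+)-catechin
Conditions: BnBr (4.4 equiv), K2CO3 (5 equiv), DMF, Ar, 0 °C → rt
Reagents that add atoms: benzyl bromide, BrCc1ccccc1
Why: Williamson ether synthesis in which carbonate deprotonates only the four phenols, so the secondary 3-OH stays free and neither stereocentre is touched.

**Step 2**
Reactants: 2 5,7,3',4'-tetra-O-benzyl-(+)-catechin
Product: 3 3-O-(phenoxythiocarbonyl)-5,7,3',4'-tetra-O-benzyl-(+)-catechin
Conditions: PhOC(S)Cl (1.5 equiv), pyridine, DMAP (cat.), CH2Cl2, 0 °C → rt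
Reagents that add atoms: O-phenyl chlorothionoformate, S=C(Cl)Oc1ccccc1
Why: DMAP-catalysed thioacylation of the only free hydroxyl gives the radical-deoxygenation precursor with retention at C3.

**Step 3**
Reactants: 3 3-O-(phenoxythiocarbonyl)-5,7,3',4'-tetra-O-benzyl-(+)-catechin
Product: 4 (2S)-5,7,3',4'-tetra-O-benzylflavan
Conditions: Bu3SnH (2 equiv, 0.3 M), AIBN (cat.), toluene, 80 °C
Reagents that add atoms: none
Why: Barton–McCombie deoxygenation, in which the stannyl radical adds to C=S, the C3–O bond fragments and the C3 radical is reduced by the concentrated tin hydride before it can open the ring; C2 is untouched and its descriptor changes from R to S only because C3 loses its oxygen.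

**Step 4**
Reactants: 5 (−)-epigallocatechin
Product: 6 5,7,3',4',5'-penta-O-benzyl-(−)-epigallocatechin
Conditions: BnBr (5.5 equiv), K2CO3 (6 equiv), degassed DMF, Ar, 0 °C → rt
Reagents that add atoms: benzyl bromide, BrCc1ccccc1
Why: Williamson ether synthesis in which carbonate deprotonates only the five phenols, so the axial secondary 3-OH stays free; excess benzyl bromide under argon should trap each phenoxide before the pyrogallol ring is oxidised or C2 epimerises through a quinone methide.

**Step 5**
Reactants: 6 5,7,3',4',5'-penta-O-benzyl-(−)-epigallocatechin; 7 3,4,5-tris(benzyloxy)benzoic acid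
Product: 8 octa-O-benzyl-(−)-epigallocatechin 3-O-gallate
Conditions: 7 (1.3 equiv), DCC (1.5 equiv), DMAP (0.2 equiv), CH2Cl2, 0 °C → rt
Reagents that add atoms: none
Why: Steglich esterification, in which the O-acylisourea of 7 is passed on by DMAP as an acylpyridinium ion to the only free hydroxyl; the C3–O bond is not broken, so C3 keeps its configuration, and the non-basic conditions leave C2 untouched.

**Step 6**
Reactants: 4 (2S)-5,7,3',4'-tetra-O-benzylflavan; 8 octa-O-benzyl-(−)-epigallocatechin 3-O-gallate
Product: 10 dodeca-O-benzyl (2S)-luteoliflavan-(4β→8)-epigallocatechin 3-O-gallate, via flavan-4-ylium DDQH ion pair 9 (not isolated)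
Conditions: 8 (3 equiv), DDQ (1.05 equiv), 4 Å MS, CH2Cl2, −20 °C; 4 in CH2Cl2 added over 2 h; then 0 °C
Reagents that add atoms: none
Why: Proposed new method: DDQ should form a charge-transfer complex with the 5,7,8a-trioxygenated A-ring of 4 and take the pseudo-axial hydride from C4 to give ion pair 9, a benzylic cation stabilised by O1, 5-OBn and 7-OBn, which is attacked by C8 of 8 in a Friedel–Crafts step before the Wheland intermediate gives its proton to the hydroquinone anion. The closest known reaction types are the DDQ oxidation of C4–H in benzylated flavans with capture by alcohols and the DDQ-mediated cross-dehydrogenative coupling of diarylmethane, xanthene and isochroman C–H bonds with electron-rich arenes; new is the capture of the flavan cation by a second flavan in the same flask. The step closes no ring. The new stereocentre C4 is controlled by the C2 aryl group of 4: in the sofa-shaped cation this group is pseudo-equatorial and the arene enters along the axial trajectory on the face of the axial H2 (chair-like transition state, 4-aryl group pseudo-axial and free of peri strain with 5-OBn), which should give the 2,4-trans (4R) isomer. The step needs hydride abstraction from 4 and not from 8, which the missing C3 oxygen of 4 secures (the C4H2 of 8 is deactivated by the β-galloyloxy group); attack at C8 and not C6 of 8, which follows from C8 lying between one benzyloxy group and the ring oxygen while C6 lies between two benzyloxy groups; and cross-coupling instead of self-coupling of 4, which the excess of 8 and the slow addition of 4 secure.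

**Step 7**
Reactants: 10 dodeca-O-benzyl (2S)-luteoliflavan-(4β→8)-epigallocatechin 3-O-gallate
Product: 11 (2S)-luteoliflavan-(4β→8)-(−)-epigallocatechin 3-O-gallate (target)
Conditions: H2 (1 atm), 20% Pd(OH)2/C, THF/MeOH/H2O, rt
Reagents that add atoms: none
Why: Heterogeneous hydrogenolysis of the twelve O-benzyl groups over Pearlman's catalyst, the usual last step for benzylated oligomeric flavan-3-ol gallates; under neutral conditions at room temperature the gallate ester, the diarylmethine C4–C8 bond and the four stereocentres should not be affected.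

**Compound list**
1 | (+)-catechin, (2R,3S)-2-(3,4-dihydroxyphenyl)chromane-3,5,7-triol | C1[C@H](O)[C@@H](c2ccc(O)c(O)c2)Oc2cc(O)cc(O)c21 | starting material
2 | (2R,3S)-5,7-bis(benzyloxy)-2-[3,4-bis(benzyloxy)phenyl]chroman-3-ol | C1[C@H](O)[C@@H](c2ccc(OCc3ccccc3)c(OCc3ccccc3)c2)Oc2cc(OCc3ccccc3)cc(OCc3ccccc3)c21 | intermediate
3 | O-{(2R,3S)-5,7-bis(benzyloxy)-2-[3,4-bis(benzyloxy)phenyl]chroman-3-yl} O-phenyl carbonothioate | C1[C@H](OC(=S)Oc2ccccc2)[C@@H](c2ccc(OCc3ccccc3)c(OCc3ccccc3)c2)Oc2cc(OCc3ccccc3)cc(OCc3ccccc3)c21 | intermediate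
4 | (2S)-5,7-bis(benzyloxy)-2-[3,4-bis(benzyloxy)phenyl]chromane | C1C[C@@H](c2ccc(OCc3ccccc3)c(OCc3ccccc3)c2)Oc2cc(OCc3ccccc3)cc(OCc3ccccc3)c21 | intermediate
5 | (−)-epigallocatechin, (2R,3R)-2-(3,4,5-trihydroxyphenyl)chromane-3,5,7-triol | O[C@@H]1Cc2c(O)cc(O)cc2O[C@@H]1c1cc(O)c(O)c(O)c1 | starting material
6 | (2R,3R)-5,7-bis(benzyloxy)-2-[3,4,5-tris(benzyloxy)phenyl]chroman-3-ol | O[C@@H]1Cc2c(OCc3ccccc3)cc(OCc3ccccc3)cc2O[C@@H]1c1cc(OCc3ccccc3)c(OCc3ccccc3)c(OCc3ccccc3)c1 | intermediate
7 | 3,4,5-tris(benzyloxy)benzoic acid (tri-O-benzylgallic acid) | O=C(O)c1cc(OCc2ccccc2)c(OCc2ccccc2)c(OCc2ccccc2)c1 | starting material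
8 | (2R,3R)-5,7-bis(benzyloxy)-2-[3,4,5-tris(benzyloxy)phenyl]chroman-3-yl 3,4,5-tris(benzyloxy)benzoate | O=C(O[C@@H]1Cc2c(OCc3ccccc3)cc(OCc3ccccc3)cc2O[C@@H]1c1cc(OCc3ccccc3)c(OCc3ccccc3)c(OCc3ccccc3)c1)c1cc(OCc3ccccc3)c(OCc3ccccc3)c(OCc3ccccc3)c1 | intermediate
9 | (2S)-5,7-bis(benzyloxy)-2-[3,4-bis(benzyloxy)phenyl]chroman-4-ylium 2,3-dichloro-5,6-dicyano-4-hydroxyphenolate (ion pair, not isolated) | [CH+]1C[C@@H](c2ccc(OCc3ccccc3)c(OCc3ccccc3)c2)Oc2cc(OCc3ccccc3)cc(OCc3ccccc3)c21.[O-]c1c(Cl)c(Cl)c(O)c(C#N)c1C#N | intermediate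
10 | (2R,3R)-5,7-bis(benzyloxy)-8-{(2S,4R)-5,7-bis(benzyloxy)-2-[3,4-bis(benzyloxy)phenyl]chroman-4-yl}-2-[3,4,5-tris(benzyloxy)phenyl]chroman-3-yl 3,4,5-tris(benzyloxy)benzoate | O=C(O[C@@H]1Cc2c(OCc5ccccc5)cc(OCc5ccccc5)c([C@@H]3C[C@@H](c4ccc(OCc5ccccc5)c(OCc5ccccc5)c4)Oc4cc(OCc5ccccc5)cc(OCc5ccccc5)c43)c2O[C@@H]1c1cc(OCc5ccccc5)c(OCc5ccccc5)c(OCc5ccccc5)c1)c1cc(OCc5ccccc5)c(OCc5ccccc5)c(OCc5ccccc5)c1 | intermediate
11 | (2R,3R)-8-[(2S,4R)-2-(3,4-dihydroxyphenyl)-5,7-dihydroxychroman-4-yl]-5,7-dihydroxy-2-(3,4,5-trihydroxyphenyl)chroman-3-yl 3,4,5-trihydroxybenzoate | O=C(O[C@@H]1Cc2c(O)cc(O)c([C@@H]3C[C@@H](c4ccc(O)c(O)c4)Oc4cc(O)cc(O)c43)c2O[C@@H]1c1cc(O)c(O)c(O)c1)c1cc(O)c(O)c(O)c1 | target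

**Step count**
Total: 7 steps. Longest linear sequence: 5 steps (1 → 2 → 3 → 4 → 10 → 11; steps 1, 2, 3, 6 and 7).

**Steps most likely to fail**

Step 6 (proposed new method). Three processes may compete with the coupling:
- proton loss from C3 of the cation followed by a second hydride abstraction, which would aromatise the upper C-ring;
- self-coupling, because 4 is itself an electron-rich arene;
- hydride abstraction from C4 of 8.

Fallback with known chemistry, setting out from 4: DDQ and 2-ethoxyethanol in CH2Cl2 at 0 °C should trap the same cation at oxygen, far faster than elimination, to give (2S,4R)-5,7-bis(benzyloxy)-2-[3,4-bis(benzyloxy)phenyl]-4-(2-ethoxyethoxy)chromane F1, whose C4 configuration is lost again on ionisation. F1 is then ionised with TMSOTf (cat.) in CH2Cl2 at −78 °C in the presence of 8 (3 equiv), a Lewis-acid Friedel–Crafts coupling of the established 4-alkoxyflavan type with no oxidant present, and the route is rejoined at 10.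

Step 4. Under basic conditions the free polyphenolate may epimerise at C2 through ring opening, be benzylated on carbon, or be oxidised at the pyrogallol ring.

Fallback setting out from 5: peracetylation (Ac2O, pyridine, rt) should give (−)-epigallocatechin hexaacetate F2. A one-pot deacetylation–benzylation (NaH, BnCl, DMF, one equivalent of water per aryl acetate, 0 °C → rt) then releases each phenoxide only in the presence of the alkylating agent. The five aryl acetates are cleaved much faster than the secondary alkyl acetate, so the product should be 3-O-acetyl-5,7,3',4',5'-penta-O-benzyl-(−)-epigallocatechin F3. Methanolysis of the remaining acetate (K2CO3 cat., MeOH/THF, rt) comes back to the route at 6.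

Step 7. Removal of twelve benzyl ethers may stop short, and prolonged exposure to the catalyst may hydrogenolyse the benzylic C2–O bonds of the pyran rings.

Fallback setting out from 10: non-reductive Lewis-acid debenzylation with BCl3 and pentamethylbenzene as cation scavenger in CH2Cl2 at −78 °C, quenched cold with methanol, should lead directly to 11; this fallback makes no new compound (F0).

**Further compounds**
F1 | step 6 | (2S,4R)-5,7-bis(benzyloxy)-2-[3,4-bis(benzyloxy)phenyl]-4-(2-ethoxyethoxy)chromane | CCOCCO[C@@H]1C[C@@H](c2ccc(OCc3ccccc3)c(OCc3ccccc3)c2)Oc2cc(OCc3ccccc3)cc(OCc3ccccc3)c21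
F2 | step 4 | (−)-epigallocatechin hexaacetate, (2R,3R)-3,5,7-triacetoxy-2-(3,4,5-triacetoxyphenyl)chromane | CC(=O)O[C@@H]1Cc2c(OC(C)=O)cc(OC(C)=O)cc2O[C@@H]1c1cc(OC(C)=O)c(OC(C)=O)c(OC(C)=O)c1
F3 | step 4 | (2R,3R)-5,7-bis(benzyloxy)-2-[3,4,5-tris(benzyloxy)phenyl]chroman-3-yl acetate | CC(=O)O[C@@H]1Cc2c(OCc3ccccc3)cc(OCc3ccccc3)cc2O[C@@H]1c1cc(OCc3ccccc3)c(OCc3ccccc3)c(OCc3ccccc3)c1
F0 | step 7 | none | none
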